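**Retrosynthetic overview**

1. Target 21 (oxolane numbering: O1, C2 pentyl, C3 ester oxygen, C4 methylene, C5; side-chain carbinol carbon C1') ⇐ desilylation ⇐ palmitoylation of the C3 hydroxyl ⇐ cis-selective hydride reduction of oxolan-3-one 17 ⇐ unmasking of a spiro-1,3-dithiane at C3 of 15.
2. Key disconnection: the C3–C4 and O1–C5 bonds of the oxolane are made together in an anionic [3+2] annulation. The C,O-dianion of hydroxy dithiane 5 supplies O1–C2–C3 and the cis-2,3-epoxy triflate 12 supplies C4–C5–C1'.
3. Enabling feature: C3 bears an oxygen, so it can be carried at the carbonyl level as a dithiane-stabilised carbanion next to the O1 alkoxide. O1 on C5 and the hydroxyl on C1' are vicinal and threo, the retron of a 5-exo opening of a cis-oxirane with inversion at C5; the epoxide strain drives the closure.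
4. Fragments: 5 from 1,3-dithiane and ethyl hexanoate, then Corey–Bakshi–Shibata reduction (sets C2). 12 from dec-9-enal by Still–Gennari olefination, reduction, Sharpless epoxidation (sets C5 and C1') and triflation.
5. Ring order: oxirane (step 5, consumed in step 7), then the oxolane (step 7, the only ring of the target). The dithiane is a temporary ring removed in step 9, and C3 is set last (step 10).

Key step: step 7

Step 1
Reactants: 1 1,3-dithiane; 2 ethyl hexanoate
Product: 4 1-(1,3-dithian-2-yl)hexan-1-one, via 2-lithio-1,3-dithiane 3 (not isolated)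
Conditions: 1 (2.1 equiv), n-BuLi (2.1 equiv), THF, −30 °C; then 2 (1.0 equiv), −78 → 0 °C; then H2O
Reagents that add atoms: none
Why: Corey–Seebach acylation of the lithiated dithiane by the ester, in which the acidic 2-acyl dithiane is deprotonated at once by the second equivalent of 3 and so should not add a second time; no stereocenter is formed.

Step 2
Reactants: 4 1-(1,3-dithian-2-yl)hexan-1-one
Product: 5 (1S)-1-(1,3-dithian-2-yl)hexan-1-ol
Conditions: (R)-2-methyl-CBS-oxazaborolidine (15 mol %), BH3·SMe2, THF, −20 °C; then MeOH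
Reagents that add atoms: none
Why: Corey–Bakshi–Shibata reduction, in which the branched dithianyl group should act as the large substituent and the n-pentyl chain as the small one, so that the (R)-catalyst gives the (S)-carbinol that becomes C2.

Step 3
Reactants: 6 dec-9-enal; 7 methyl bis(2,2,2-trifluoroethoxy)phosphorylacetate
Product: 9 methyl (2Z)-dodeca-2,11-dienoate, via potassium phosphonate carbanion 8 (not isolated)
Conditions: 7, KN(SiMe3)2, 18-crown-6, THF, −78 °C; then 6
Reagents that add atoms: none
Why: Still–Gennari variant of the Horner–Wadsworth–Emmons olefination, in which fast irreversible elimination from the kinetic adduct of the electron-poor phosphonate should give the Z-enoate needed for a cis-oxirane.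

Step 4
Reactants: 9 methyl (2Z)-dodeca-2,11-dienoate
Product: 10 (2Z)-dodeca-2,11-dien-1-ol
Conditions: i-Bu2AlH (2.2 equiv), CH2Cl2, −78 °C; then aq. potassium sodium tartrate
Reagents that add atoms: none
Why: 1,2-reduction of the enoate by the aluminium hydride, which should leave both double bonds and the Z geometry untouched.

Step 5
Reactants: 10 (2Z)-dodeca-2,11-dien-1-ol
Product: 11 [(2S,3R)-3-(non-8-en-1-yl)oxiran-2-yl]methanol
Conditions: Ti(OiPr)4 (10 mol %), L-(+)-diethyl tartrate (12 mol %), t-BuOOH, 4 Å molecular sieves, CH2Cl2, −20 °C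
Reagents that add atoms: tert-butyl hydroperoxide, CC(C)(C)OO
Why: Sharpless asymmetric epoxidation, in which the titanium tartrate complex binds the allylic hydroxyl and delivers oxygen to one face of the Z-alkene, setting C5 (S, to be inverted in step 7) and C1' (R), while the remote terminal alkene has no directing group and should not react.

Step 6
Reactants: 11 [(2S,3R)-3-(non-8-en-1-yl)oxiran-2-yl]methanol
Product: 12 [(2S,3R)-3-(non-8-en-1-yl)oxiran-2-yl]methyl trifluoromethanesulfonate
Conditions: Tf2O, 2,6-lutidine, CH2Cl2, −78 °C; used at once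
Reagents that add atoms: trifluoromethanesulfonic anhydride, O=S(=O)(OS(=O)(=O)C(F)(F)F)C(F)(F)F
Why: O-sulfonylation of the primary alcohol with a hindered base that should spare the oxirane; no stereocenter is touched.

Step 7
Reactants: 5 (1S)-1-(1,3-dithian-2-yl)hexan-1-ol; 12 [(2S,3R)-3-(non-8-en-1-yl)oxiran-2-yl]methyl trifluoromethanesulfonate
Product: 15 (1R)-1-[(1S,3R)-1-pentyl-2-oxa-6,10-dithiaspiro[4.5]decan-3-yl]dec-9-en-1-ol, via C,O-dilithio dianion 13 (not isolated), via lithium epoxy alkoxide 14 (not isolated)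
Conditions: 5, n-BuLi (2.2 equiv), THF, −30 → 0 °C; then 12 (in Et2O), −78 °C; then DMPU, −78 → 40 °C; then H2O
Reagents that add atoms: none
Why: Double deprotonation gives the C,O-dilithio species 13, whose dithiane-stabilised carbanion (C3) displaces the primary triflate of 12 by SN2 (C3–C4 bond), and on warming the lithium alkoxide O1 of 14 opens the oxirane at its nearer carbon C5 with inversion (O1–C5 bond), the release of epoxide strain making the closure irreversible. The closest known reaction types are the domino C-alkylation/O-cyclisation of 1,3-dianions with epihalohydrins or 2,3-epoxy sulfonates to 2-(hydroxyalkyl)oxolanes and the alkylation of 2-lithio-1,3-dithianes with primary triflates. The oxolane closes in the 5-exo-tet mode, favoured over 6-endo attack at the far oxirane carbon for an alkyl-substituted epoxide and helped by the geminal disubstitution at the spiro carbon (Thorpe–Ingold effect). C5 (R) is set by SN2 inversion of the (S)-oxirane carbon, C1' (R) keeps the configuration given by the Sharpless epoxidation because its C–O bond is not broken, and C2 (S) is carried over from 5, so the 2,5-trans ring and the threo O1/hydroxyl pair follow stereospecifically from the cis-epoxide and not from any facial selection. The step needs C- before O-alkylation and attack at the triflate carbon before the oxirane, which the far higher nucleophilicity of the carbanion and the leaving-group ability of triflate at −78 °C should secure; the β-oxygen is present as an oxide, which cannot be eliminated, so the carbanion does not collapse to a ketene dithioacetal.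

Step 8
Reactants: 15 (1R)-1-[(1S,3R)-1-pentyl-2-oxa-6,10-dithiaspiro[4.5]decan-3-yl]dec-9-en-1-ol
Product: 16 tert-butyl(dimethyl){[(1R)-1-[(1S,3R)-1-pentyl-2-oxa-6,10-dithiaspiro[4.5]decan-3-yl]dec-9-en-1-yl]oxy}silane
Conditions: TBSOTf, 2,6-lutidine, CH2Cl2, 0 °C
Reagents that add atoms: tert-butyldimethylsilyl trifluoromethanesulfonate, CC(C)(C)[Si](C)(C)OS(=O)(=O)C(F)(F)F
Why: silylation of the only free hydroxyl, so that the C1' oxygen stays masked while the C3 oxygen is developed and acylated.

Step 9
Reactants: 16 tert-butyl(dimethyl){[(1R)-1-[(1S,3R)-1-pentyl-2-oxa-6,10-dithiaspiro[4.5]decan-3-yl]dec-9-en-1-yl]oxy}silane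
Product: 17 (2S,5R)-5-[(1R)-1-{[tert-butyl(dimethyl)silyl]oxy}dec-9-en-1-yl]-2-pentyloxolan-3-one
Conditions: PhI(OCOCF3)2, NaHCO3, MeCN/H2O (9:1), 0 °C
Reagents that add atoms: water, O
Why: oxidative dithioacetal hydrolysis (S-activation by the hypervalent iodine reagent, ring opening to a thionium ion, capture by water), run short and buffered so that the terminal alkene, the silyl ether and the enolisable C2 center should survive.

Step 10
Reactants: 17 (2S,5R)-5-[(1R)-1-{[tert-butyl(dimethyl)silyl]oxy}dec-9-en-1-yl]-2-pentyloxolan-3-one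
Product: 18 (2S,3S,5R)-5-[(1R)-1-{[tert-butyl(dimethyl)silyl]oxy}dec-9-en-1-yl]-2-pentyloxolan-3-ol
Conditions: LiBH(s-Bu)3, THF, −78 °C; then H2O
Reagents that add atoms: none
Why: bulky-hydride reduction of a 2-substituted oxolan-3-one, in which the hydride should approach from the ring face opposite the adjacent C2 pentyl group and so place the new C3 hydroxyl cis to pentyl (3S).

Step 11
Reactants: 18 (2S,3S,5R)-5-[(1R)-1-{[tert-butyl(dimethyl)silyl]oxy}dec-9-en-1-yl]-2-pentyloxolan-3-ol; 19 hexadecanoyl chloride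
Product: 20 (2S,3S,5R)-5-[(1R)-1-{[tert-butyl(dimethyl)silyl]oxy}dec-9-en-1-yl]-2-pentyloxolan-3-yl hexadecanoate
Conditions: pyridine, DMAP (cat.), CH2Cl2, 0 → 23 °C
Reagents that add atoms: none
Why: nucleophile-catalysed acylation (acylpyridinium) of the only free hydroxyl; the C3–O bond is not broken, so the configuration is kept.

Step 12
Reactants: 20 (2S,3S,5R)-5-[(1R)-1-{[tert-butyl(dimethyl)silyl]oxy}dec-9-en-1-yl]-2-pentyloxolan-3-yl hexadecanoate
Product: 21 (2S,3S,5R)-5-[(1R)-1-hydroxydec-9-en-1-yl]-2-pentyloxolan-3-yl hexadecanoate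
Conditions: HF·pyridine, THF/pyridine, 0 → 23 °C
Reagents that add atoms: none
Why: fluoride-driven silyl ether cleavage under buffered conditions that should leave the ester, the alkene and the ring untouched, the 3,5-trans arrangement making acyl migration to the freed hydroxyl unlikely.

**Compound list**

1 | 1,3-dithiane | C1CSCSC1 | starting material
2 | ethyl hexanoate | CCCCCC(=O)OCC | starting material
3 | 2-lithio-1,3-dithiane (formed in the flask) | [Li]C1SCCCS1 | intermediate
4 | 1-(1,3-dithian-2-yl)hexan-1-one | CCCCCC(=O)C1SCCCS1 | intermediate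
5 | (1S)-1-(1,3-dithian-2-yl)hexan-1-ol | CCCCC[C@H](O)C1SCCCS1 | intermediate
6 | dec-9-enal | C=CCCCCCCCC=O | starting material
7 | methyl bis(2,2,2-trifluoroethoxy)phosphorylacetate | COC(=O)CP(=O)(OCC(F)(F)F)OCC(F)(F)F | starting material
8 | potassium carbanion of 7 (formed in the flask) | [K+].COC(=O)[CH-]P(=O)(OCC(F)(F)F)OCC(F)(F)F | intermediate
9 | methyl (2Z)-dodeca-2,11-dienoate | C=CCCCCCCC/C=C\C(=O)OC | intermediate
10 | (2Z)-dodeca-2,11-dien-1-ol | C=CCCCCCCC/C=C\CO | intermediate
11 | [(2S,3R)-3-(non-8-en-1-yl)oxiran-2-yl]methanol | C=CCCCCCCC[C@H]1O[C@H]1CO | intermediate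
12 | [(2S,3R)-3-(non-8-en-1-yl)oxiran-2-yl]methyl trifluoromethanesulfonate | C=CCCCCCCC[C@H]1O[C@H]1COS(=O)(=O)C(F)(F)F | intermediate
13 | dilithium (1S)-1-(1,3-dithian-2-id-2-yl)hexan-1-olate (formed in the flask) | [Li+].[Li+].[O-][C@@H](CCCCC)[C-]1SCCCS1 | intermediate
14 | lithium (1S)-1-(2-{[(2S,3R)-3-(non-8-en-1-yl)oxiran-2-yl]methyl}-1,3-dithian-2-yl)hexan-1-olate (formed in the flask) | [Li+].C=CCCCCCCC[C@H]1O[C@H]1CC2(SCCCS2)[C@H](CCCCC)[O-] | intermediate
15 | (1R)-1-[(1S,3R)-1-pentyl-2-oxa-6,10-dithiaspiro[4.5]decan-3-yl]dec-9-en-1-ol | C=CCCCCCCC[C@@H](O)[C@H]1CC2(SCCCS2)[C@H](CCCCC)O1 | intermediate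
16 | tert-butyl(dimethyl){[(1R)-1-[(1S,3R)-1-pentyl-2-oxa-6,10-dithiaspiro[4.5]decan-3-yl]dec-9-en-1-yl]oxy}silane | C=CCCCCCCC[C@@H](O[Si](C)(C)C(C)(C)C)[C@H]1CC2(SCCCS2)[C@H](CCCCC)O1 | intermediate
17 | (2S,5R)-5-[(1R)-1-{[tert-butyl(dimethyl)silyl]oxy}dec-9-en-1-yl]-2-pentyloxolan-3-one | C=CCCCCCCC[C@@H](O[Si](C)(C)C(C)(C)C)[C@H]1CC(=O)[C@H](CCCCC)O1 | intermediate
18 | (2S,3S,5R)-5-[(1R)-1-{[tert-butyl(dimethyl)silyl]oxy}dec-9-en-1-yl]-2-pentyloxolan-3-ol | C=CCCCCCCC[C@@H](O[Si](C)(C)C(C)(C)C)[C@H]1C[C@H](O)[C@H](CCCCC)O1 | intermediate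
19 | hexadecanoyl chloride (palmitoyl chloride) | CCCCCCCCCCCCCCCC(=O)Cl | starting material
20 | (2S,3S,5R)-5-[(1R)-1-{[tert-butyl(dimethyl)silyl]oxy}dec-9-en-1-yl]-2-pentyloxolan-3-yl hexadecanoate | C=CCCCCCCC[C@@H](O[Si](C)(C)C(C)(C)C)[C@H]1C[C@H](OC(=O)CCCCCCCCCCCCCCC)[C@H](CCCCC)O1 | intermediate
21 | (2S,3S,5R)-5-[(1R)-1-hydroxydec-9-en-1-yl]-2-pentyloxolan-3-yl hexadecanoate | C=CCCCCCCC[C@@H](O)[C@H]1C[C@H](OC(=O)CCCCCCCCCCCCCCC)[C@H](CCCCC)O1 | target

**Step count and risks**

Total step count: 12. Longest linear sequence: 10 steps (steps 3 to 12, from dec-9-enal).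

The three steps most likely to fail:

Step 7. The second deprotonation next to the alkoxide may be slow or incomplete, and the alkoxide may compete with the carbanion for the triflate (O- instead of C-alkylation), so the annulation may stall at the alkylation stage or give mixtures. Fallback (sets out from 2 and 12, returns at 17): lithiated methyl phenyl sulfone is acylated with 2 to give 1-(phenylsulfonyl)heptan-2-one F1. Asymmetric hydrogenation with RuCl2[(S)-BINAP] and H2 in MeOH should give (2S)-1-(phenylsulfonyl)heptan-2-ol F2, the sense being taken by analogy with β-keto esters. This is a β-hydroxy sulfone, a class whose double deprotonation with n-BuLi is classical. Treatment with 12 as in step 7 should give (1R)-1-[(2R,5S)-5-pentyl-4-(phenylsulfonyl)oxolan-2-yl]dec-9-en-1-ol F3, in which the configuration at the sulfonyl carbon does not matter. Silylation (TBSOTf, 2,6-lutidine) gives its silyl ether, tert-butyl(dimethyl){[(1R)-1-[(2R,5S)-5-pentyl-4-(phenylsulfonyl)oxolan-2-yl]dec-9-en-1-yl]oxy}silane F4. Deprotonation with LiN(i-Pr)2 and oxidation of the carbanion with MoO5·pyridine·HMPA (oxidative desulfonylation) should then give ketone 17.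

Step 9. Hydrolysis of a hindered dithioacetal flanked by an oxygen-bearing carbon may be sluggish, and forcing it may bring over-oxidation at sulfur, attack on the alkene or enolisation with loss of configuration at C2. Fallback (sets out from 16, returns at 17): one sulfur of 16 is oxidised with NaIO4 (MeOH/H2O, 0 °C) to (1S,3R)-3-[(1R)-1-{[tert-butyl(dimethyl)silyl]oxy}dec-9-en-1-yl]-1-pentyl-2-oxa-6,10-dithiaspiro[4.5]decane 6-oxide F5. Pummerer activation ((CF3CO)2O, 2,6-lutidine, MeCN; then aq. NaHCO3) should then open the S-oxidised ring and hydrolyse the thionium ion to 17 under non-oxidising, nearly neutral conditions.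

Step 10. Facial selectivity may be poor, because the C5 side chain sits on the ring face that the hydride has to use. Fallback (sets out from 17, returns at 20): reduction under whichever conditions favour the other face (for example NaBH4, MeOH, −40 °C) gives (2S,3R,5R)-5-[(1R)-1-{[tert-butyl(dimethyl)silyl]oxy}dec-9-en-1-yl]-2-pentyloxolan-3-ol F6. Mitsunobu esterification of it with hexadecanoic acid (PPh3, diisopropyl azodicarboxylate, toluene) inverts C3 and installs the palmitate in one step, giving 20 directly.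

**Further compounds**

F1 | step 7 | 1-(phenylsulfonyl)heptan-2-one | CCCCCC(=O)CS(=O)(=O)c1ccccc1
F2 | step 7 | (2S)-1-(phenylsulfonyl)heptan-2-ol | CCCCC[C@H](O)CS(=O)(=O)c1ccccc1
F3 | step 7 | (1R)-1-[(2R,5S)-5-pentyl-4-(phenylsulfonyl)oxolan-2-yl]dec-9-en-1-ol | C=CCCCCCCC[C@@H](O)[C@H]1CC(S(=O)(=O)c2ccccc2)[C@H](CCCCC)O1
F4 | step 7 | tert-butyl(dimethyl){[(1R)-1-[(2R,5S)-5-pentyl-4-(phenylsulfonyl)oxolan-2-yl]dec-9-en-1-yl]oxy}silane | C=CCCCCCCC[C@@H](O[Si](C)(C)C(C)(C)C)[C@H]1CC(S(=O)(=O)c2ccccc2)[C@H](CCCCC)O1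
F5 | step 9 | (1S,3R)-3-[(1R)-1-{[tert-butyl(dimethyl)silyl]oxy}dec-9-en-1-yl]-1-pentyl-2-oxa-6,10-dithiaspiro[4.5]decane 6-oxide | C=CCCCCCCC[C@@H](O[Si](C)(C)C(C)(C)C)[C@H]1CC2(SCCCS2=O)[C@H](CCCCC)O1
F6 | step 10 | (2S,3R,5R)-5-[(1R)-1-{[tert-butyl(dimethyl)silyl]oxy}dec-9-en-1-yl]-2-pentyloxolan-3-ol | C=CCCCCCCC[C@@H](O[Si](C)(C)C(C)(C)C)[C@H]1C[C@@H](O)[C@H](CCCCC)O1
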